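**Plan**

- Retrosynthesis cuts, in order: the C4–CHO bond on ring A, the two O-methyl bonds, the pyranone (C8–acyl and C7–O bonds), the lactone C11–O10 bond, then ring B itself at C9–C9a.
- Ring B carries four contiguous oxygenated carbons (C9a, C5a, C6, C7) followed by C8 and the methyl-bearing C9. These map onto the four carbons of a squarate plus the two alkene carbons of a propenyl group, with the ring-A aryloxy group already on the squarate.
- Forward: ring A is bought as everninic acid and joined through oxygen to a chloro methoxy squarate; propenyllithium adds; thermal ring expansion builds ring B as a hydroquinone.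
- Then the seven-membered lactone is closed, the pyranone is annulated with 3-methylbut-2-enoic acid, both methyl ethers are cleaved and ring A is formylated.
- The target has no stereocentre; the racemic carbinol carbon and the propenyl geometry of the key-step precursor disappear on aromatization, so no stereocontrol is needed.

Key step: step 5

Remark: positions are cited in depsidone numbering (ring A C1–C4a, O5, ring B C5a–C9a, O10, lactone carbonyl C11). Everninic acid and squaric acid are taken as purchasable. The ring-A oxygen is carried as a methyl ether to survive the acidic annulation, and the carboxyl as a benzyl ester so the acid can be freed by hydrogenolysis.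

**Step 1**
Reactants: 1 2-hydroxy-4-methoxy-6-methylbenzoic acid (everninic acid)
Product: 2 benzyl 2-hydroxy-4-methoxy-6-methylbenzoate
Conditions: BnBr, KHCO3, DMF, rt to 40 °C
Reagents that add atoms: benzyl bromide, BrCc1ccccc1
Why: Carboxylate SN2 alkylation, in which hydrogencarbonate deprotonates only the acid and the hydrogen-bonded 2-hydroxyl stays free, so the ester should form without phenol benzylation.

**Step 2**
Reactants: 3 squaric acid (3,4-dihydroxycyclobut-3-ene-1,2-dione)
Product: 4 3,4-dichlorocyclobut-3-ene-1,2-dione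
Conditions: (COCl)2, DMF (cat.), CH2Cl2, 40 °C
Reagents that add atoms: oxalyl chloride, ClC(=O)C(Cl)=O
Why: Chlorodehydroxylation of a vinylogous carboxylic acid under Vilsmeier-type catalysis, the standard preparation of squaric acid dichloride.

**Step 3**
Reactants: 4 3,4-dichlorocyclobut-3-ene-1,2-dione; 2 benzyl 2-hydroxy-4-methoxy-6-methylbenzoate
Product: 6 benzyl 4-methoxy-2-[(2-methoxy-3,4-dioxocyclobut-1-en-1-yl)oxy]-6-methylbenzoate, via 3-chloro-4-methoxycyclobut-3-ene-1,2-dione 5 (not isolated)
Conditions: MeOH (1.0 equiv), CH2Cl2, 0 °C to rt, argon purge; then 2, Et3N, CH2Cl2, −20 to 0 °C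
Reagents that add atoms: methanol, CO
Why: Two successive addition–elimination substitutions on a vinylogous acid chloride, in which neutral methanol replaces only the first chloride because the ester chloride 5 is deactivated, and the phenoxide of 2 then displaces chloride, a far better leaving group than methoxide.

**Step 4**
Reactants: 7 (E)-1-bromoprop-1-ene; 6 benzyl 4-methoxy-2-[(2-methoxy-3,4-dioxocyclobut-1-en-1-yl)oxy]-6-methylbenzoate
Product: 9 benzyl 2-{[3-hydroxy-2-methoxy-4-oxo-3-((E)-prop-1-enyl)cyclobut-1-en-1-yl]oxy}-4-methoxy-6-methylbenzoate (racemic at the carbinol carbon), via (E)-prop-1-enyllithium 8 (not isolated)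
Conditions: 7, t-BuLi (2.0 equiv), Et2O, −78 °C; cannulated into 6, THF, −78 °C; aq. NH4Cl, −78 °C
Reagents that add atoms: none
Why: Lithium–bromine exchange with retention of alkene geometry, then 1,2-addition of the alkenyllithium to a squarate carbonyl; the carbonyl vinylogous to the weakly donating, bulky aryloxy group (and next to the small methoxy carbon) is the more electrophilic and more accessible one, the hindered benzoate should be untouched at −78 °C, and the new carbinol centre is racemic and erased in step 5.

**Step 5**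
Reactants: 9 benzyl 2-{[3-hydroxy-2-methoxy-4-oxo-3-((E)-prop-1-enyl)cyclobut-1-en-1-yl]oxy}-4-methoxy-6-methylbenzoate
Product: 12 benzyl 2-(3,6-dihydroxy-2-methoxy-5-methylphenoxy)-4-methoxy-6-methylbenzoate, via dienylketene 10 (not isolated), via cyclohexa-2,4-dienone 11 (not isolated)
Conditions: degassed toluene, 110 °C, Ar
Reagents that add atoms: none
Why: Thermal conrotatory four-electron opening of the cyclobutenone breaks the bond between the carbonyl carbon and the carbinol carbon and gives dienylketene 10. Six-electron disrotatory electrocyclization then joins the ketene carbon to the methyl-bearing alkene terminus, closing ring B as cyclohexadienone 11, which enolizes to hydroquinone 12. This is the Moore rearrangement of squarate-derived 4-alkenyl-4-hydroxycyclobutenones, here with an aryloxy group in place of one alkoxy group. No stereocentre remains, since the carbinol carbon, the sp3 carbon of 11 and the propenyl geometry all become part of the arene. The step is regiospecific: the ketene carbon becomes the phenol beside the methyl group (the later lactone oxygen), the carbinol carbon becomes the phenol beside the only ring hydrogen (the later pyran oxygen), and the aryloxy and methoxy carbons become C5a and C6. The one selectivity needed is outward rotation of the hydroxyl so that the propenyl group turns inward toward the ketene, which the donor hydroxyl secures by torquoselectivity; degassed solvent protects the electron-rich hydroquinone from oxidation.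

**Step 6**
Reactants: 12 benzyl 2-(3,6-dihydroxy-2-methoxy-5-methylphenoxy)-4-methoxy-6-methylbenzoate
Product: 13 2-(3,6-dihydroxy-2-methoxy-5-methylphenoxy)-4-methoxy-6-methylbenzoic acid
Conditions: H2 (1 atm), 10% Pd/C, EtOAc, rt
Reagents that add atoms: none
Why: Hydrogenolysis of a benzyl ester, which leaves the aryl methyl ethers and the diaryl ether alone and, being reductive, should return any quinone formed by stray oxidation to the hydroquinone.

**Step 7**
Reactants: 13 2-(3,6-dihydroxy-2-methoxy-5-methylphenoxy)-4-methoxy-6-methylbenzoic acid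
Product: 14 7-hydroxy-3,6-dimethoxy-1,9-dimethyl-11H-dibenzo[b,e][1,4]dioxepin-11-one
Conditions: DCC, CH2Cl2 (high dilution), 0 °C to rt, Ar
Reagents that add atoms: none
Why: Carbodiimide lactonization of a 2-(2-hydroxyphenoxy)benzoic acid, the classical depsidone closure, in which only the hydroxyl ortho to the ether bridge can reach the activated carboxyl to form the seven-membered ring and dilution suppresses intermolecular esterification.

**Step 8**
Reactants: 14 7-hydroxy-3,6-dimethoxy-1,9-dimethyl-11H-dibenzo[b,e][1,4]dioxepin-11-one; 15 3-methylbut-2-enoic acid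
Product: 17 3,6-dimethoxy-1,9-dimethyl-11H-dibenzo[b,e][1,4]dioxepin-11-one bearing a 2,2-dimethyl-2,3-dihydro-4H-pyran-4-one fused across C7 (ring oxygen) and C8 (ketone carbon), via 8-(3-methylbut-2-enoyl) phenol 16 (not isolated)
Conditions: 15 (1.1 equiv), P2O5/MeSO3H (1:10 w/w), 60–70 °C
Reagents that add atoms: none
Why: Friedel–Crafts acylation at C8, the only free position of ring B (ortho to the 7-hydroxyl, para to the ether oxygen), followed by acid-mediated intramolecular oxa-Michael addition of the 7-hydroxyl to enone 16, the standard one-pot route from phenols to 2,2-dimethylchroman-4-ones; ring A is deactivated by the lactone carbonyl and has no free hydroxyl.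

**Step 9**
Reactants: 17 the 3,6-dimethoxy pyranone-fused depsidone
Product: 18 3,6-dihydroxy-1,9-dimethyl-11H-dibenzo[b,e][1,4]dioxepin-11-one bearing the 2,2-dimethyl-2,3-dihydro-4H-pyran-4-one fused across C7 (ring oxygen) and C8 (ketone carbon)
Conditions: BBr3 (6 equiv), CH2Cl2, −78 to 0 °C; then H2O
Reagents that add atoms: none
Why: Lewis-acid cleavage of aryl methyl ethers, in which bromide attacks the methyl group of each boron-complexed ether, while the lactone and the pyranone oxygen, a vinylogous ester oxygen of low basicity, should survive at low temperature.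

**Step 10**
Reactants: 18 the 3,6-dihydroxy pyranone-fused depsidone
Product: 20 target: 4-formyl-3,6-dihydroxy-1,9-dimethyl-11H-dibenzo[b,e][1,4]dioxepin-11-one bearing the 2,2-dimethyl-2,3-dihydro-4H-pyran-4-one fused across C7 (ring oxygen) and C8 (ketone carbon), via chloro(methoxy)methyl arene 19 (not isolated)
Conditions: Cl2CHOMe, TiCl4, CH2Cl2, 0 °C to rt; then 1 M aq. HCl
Reagents that add atoms: dichloromethyl methyl ether, COC(Cl)Cl; water, O
Why: Rieche formylation, in which the titanium phenoxide of the ring-A hydroxyl directs the electrophile to an ortho carbon, C4 (between the hydroxyl and the bridging ether oxygen, para to the methyl) being expected over the more hindered C2 beside the methyl group; ring B has no free position, and hydrolysis of 19 gives the hydrogen-bonded salicylaldehyde.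

**Compound list**

1 | 2-hydroxy-4-methoxy-6-methylbenzoic acid (everninic acid) | COc1cc(C)c(C(=O)O)c(O)c1 | starting material
2 | benzyl 2-hydroxy-4-methoxy-6-methylbenzoate | COc1cc(C)c(C(=O)OCc2ccccc2)c(O)c1 | intermediate
3 | squaric acid (3,4-dihydroxycyclobut-3-ene-1,2-dione) | OC1=C(O)C(=O)C1=O | starting material
4 | 3,4-dichlorocyclobut-3-ene-1,2-dione | ClC1=C(Cl)C(=O)C1=O | intermediate
5 | 3-chloro-4-methoxycyclobut-3-ene-1,2-dione | COC1=C(Cl)C(=O)C1=O | intermediate
6 | benzyl 4-methoxy-2-[(2-methoxy-3,4-dioxocyclobut-1-en-1-yl)oxy]-6-methylbenzoate | COC1=C(Oc2cc(OC)cc(C)c2C(=O)OCc2ccccc2)C(=O)C1=O | intermediate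
7 | (E)-1-bromoprop-1-ene | C/C=C/Br | starting material
8 | (E)-prop-1-enyllithium | C/C=C/[Li] | intermediate
9 | benzyl 2-{[3-hydroxy-2-methoxy-4-oxo-3-((E)-prop-1-enyl)cyclobut-1-en-1-yl]oxy}-4-methoxy-6-methylbenzoate (racemic) | O=C1C(Oc2cc(OC)cc(C)c2C(=O)OCc2ccccc2)=C(OC)C1(O)/C=C/C | intermediate
10 | benzyl 2-{[(3Z,5E)-4-hydroxy-3-methoxy-1-oxohepta-1,3,5-trien-2-yl]oxy}-4-methoxy-6-methylbenzoate (dienylketene) | O=C=C(Oc1cc(OC)cc(C)c1C(=O)OCc1ccccc1)/C(OC)=C(O)\C=C\C | intermediate
11 | benzyl 2-[(3-hydroxy-2-methoxy-5-methyl-6-oxocyclohexa-1,3-dien-1-yl)oxy]-4-methoxy-6-methylbenzoate (racemic) | O=C1C(Oc2cc(OC)cc(C)c2C(=O)OCc2ccccc2)=C(OC)C(O)=CC1C | intermediate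
12 | benzyl 2-(3,6-dihydroxy-2-methoxy-5-methylphenoxy)-4-methoxy-6-methylbenzoate | Cc1cc(O)c(OC)c(Oc2cc(OC)cc(C)c2C(=O)OCc2ccccc2)c1O | intermediate
13 | 2-(3,6-dihydroxy-2-methoxy-5-methylphenoxy)-4-methoxy-6-methylbenzoic acid | Cc1cc(O)c(OC)c(Oc2cc(OC)cc(C)c2C(=O)O)c1O | intermediate
14 | 7-hydroxy-3,6-dimethoxy-1,9-dimethyl-11H-dibenzo[b,e][1,4]dioxepin-11-one | Cc1cc(OC)cc2c1C(=O)Oc1c(C)cc(O)c(OC)c1O2 | intermediate
15 | 3-methylbut-2-enoic acid | CC(C)=CC(=O)O | starting material
16 | 7-hydroxy-3,6-dimethoxy-1,9-dimethyl-8-(3-methylbut-2-enoyl)-11H-dibenzo[b,e][1,4]dioxepin-11-one | Cc1cc(OC)cc2c1C(=O)Oc1c(C)c(C(=O)C=C(C)C)c(O)c(OC)c1O2 | intermediate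
17 | 3,6-dimethoxy-1,9-dimethyl depsidone with a 2,2-dimethyl-2,3-dihydro-4H-pyran-4-one fused across C7 (ring oxygen) and C8 (ketone carbon) | Cc1cc(OC)cc2c1C(=O)Oc1c(C)c3c(c(OC)c1O2)OC(C)(C)CC3=O | intermediate
18 | 3,6-dihydroxy-1,9-dimethyl depsidone with the same fused pyranone | Cc1cc(O)cc2c1C(=O)Oc1c(C)c3c(c(O)c1O2)OC(C)(C)CC3=O | intermediate
19 | 4-[chloro(methoxy)methyl] derivative of 18 (racemic) | Cc1cc(O)c(C(Cl)OC)c2c1C(=O)Oc1c(C)c3c(c(O)c1O2)OC(C)(C)CC3=O | intermediate
20 | 4-formyl-3,6-dihydroxy-1,9-dimethyl depsidone with the same fused pyranone (CNP0271978.0) | Cc1cc(O)c(C=O)c2c1C(=O)Oc1c(C)c3c(c(O)c1O2)OC(C)(C)CC3=O | target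

**Step count**

Total step count: 10. Longest linear sequence: 9 steps (step 2 then steps 3–10; equally step 1 then steps 3–10).

**Steps most likely to fail**

Step 4. The alkenyllithium may attack the carbonyl next to the aryloxy carbon, or expel aryloxide by conjugate addition, so that the four oxygens of ring B end up in the wrong order. The fallback removes the choice by symmetry and sets out from 4 and 2. Two equivalents of 2 with Et3N in CH2Cl2 should give 3,4-bis[2-(benzyloxycarbonyl)-5-methoxy-3-methylphenoxy]cyclobut-3-ene-1,2-dione F1, whose carbonyls are equivalent. Addition of 8 at −78 °C should give 2,3-bis[2-(benzyloxycarbonyl)-5-methoxy-3-methylphenoxy]-4-hydroxy-4-[(E)-prop-1-enyl]cyclobut-2-en-1-one F2. The aryloxy group on the enone β-carbon (next to the carbinol) is a vinylogous aryl ester and should be exchanged for methoxy by MeOH/Et3N at 0 °C through addition–elimination, whereas the α-aryloxy group cannot leave. This returns one equivalent of 2 and rejoins the route at 9.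

Step 10. The formyl group may enter at C2 (ortho to the hydroxyl, para to the ether oxygen) instead of C4, as ring-A halogenations of related depsidones tend to do. The fallback uses that same bias to block C2 and sets out from 18. NBS (1 equiv, MeCN, 0 °C) should give the 2-bromo derivative of 18, F3. Rieche formylation (Cl2CHOMe, TiCl4) can then only reach C4 and should give the 2-bromo-4-formyl compound F4. Hydrodebromination with Pd(PPh3)4 and HCO2Na in DMF at 80 °C, which spares the chelated aldehyde, comes back to the route at 20.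

Step 8. Acylation at the hindered C8 may be slow, and the hot acid medium may sulfonylate the phenol or acylate ring A. The fallback builds the pyranone without strong acid and sets out from 14. O-Alkylation with 3-chloro-3-methylbut-1-yne (K2CO3, KI, CuI cat., acetone) should give 3,6-dimethoxy-1,9-dimethyl-7-[(2-methylbut-3-yn-2-yl)oxy]-11H-dibenzo[b,e][1,4]dioxepin-11-one F5. Aromatic Claisen rearrangement and ring closure in N,N-diethylaniline at 180 °C can only engage C8 and should give the 2,2-dimethyl-2H-pyran-fused depsidone F6. Mukaiyama hydration (Co(acac)2, PhSiH3, O2, THF) should place the hydroxyl on the benzylic carbon to give the pyran-4-ol F7. Dess–Martin periodinane oxidation rejoins the route at 17.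

**Further compounds**

F1 | step 4 | 3,4-bis[2-(benzyloxycarbonyl)-5-methoxy-3-methylphenoxy]cyclobut-3-ene-1,2-dione | O=C1C(=O)C(Oc2cc(OC)cc(C)c2C(=O)OCc2ccccc2)=C1Oc1cc(OC)cc(C)c1C(=O)OCc1ccccc1
F2 | step 4 | 2,3-bis[2-(benzyloxycarbonyl)-5-methoxy-3-methylphenoxy]-4-hydroxy-4-[(E)-prop-1-enyl]cyclobut-2-en-1-one (racemic) | O=C1C(Oc2cc(OC)cc(C)c2C(=O)OCc2ccccc2)=C(Oc2cc(OC)cc(C)c2C(=O)OCc2ccccc2)C1(O)/C=C/C
F3 | step 10 | 2-bromo derivative of 18 | Cc1c(Br)c(O)cc2c1C(=O)Oc1c(C)c3c(c(O)c1O2)OC(C)(C)CC3=O
F4 | step 10 | 2-bromo derivative of 20 | Cc1c(Br)c(O)c(C=O)c2c1C(=O)Oc1c(C)c3c(c(O)c1O2)OC(C)(C)CC3=O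
F5 | step 8 | 3,6-dimethoxy-1,9-dimethyl-7-[(2-methylbut-3-yn-2-yl)oxy]-11H-dibenzo[b,e][1,4]dioxepin-11-one | Cc1cc(OC)cc2c1C(=O)Oc1c(C)cc(OC(C)(C)C#C)c(OC)c1O2
F6 | step 8 | 3,6-dimethoxy-1,9-dimethyl depsidone with a 2,2-dimethyl-2H-pyran fused across C7 (ring oxygen) and C8 (alkene carbon) | Cc1cc(OC)cc2c1C(=O)Oc1c(C)c3c(c(OC)c1O2)OC(C)(C)C=C3
F7 | step 8 | 3,6-dimethoxy-1,9-dimethyl depsidone with a 4-hydroxy-2,2-dimethyl-3,4-dihydro-2H-pyran fused across C7 (ring oxygen) and C8 (carbinol carbon), racemic | Cc1cc(OC)cc2c1C(=O)Oc1c(C)c3c(c(OC)c1O2)OC(C)(C)CC3O
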